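**A direct plan and its weak points**

A direct plan would make ring A as the salicylic acid A1 and ring B as the aryl fluoride A2, and would join them by nucleophilic aromatic substitution of the phenoxide of A1 on the fluorine-bearing carbon of A2.
It would set the benzylic stereocentre by sparteine-mediated lithiation of an isopentyl carbamate, transmetalation to the secondary alkylzinc A3 and a Negishi arylation, and would bring in the carboxyl group by directed ortho-lithiation and CO2.
- **The late ether-forming substitution** would be weakest. A dianion whose phenoxide stands para to the benzylic methoxy group would be heated in base with a hindered, singly activated fluoroarene that carries a free aldehyde. This invites quinone-methide loss of the stereocentre and aldehyde side reactions on the most precious material.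
- **The coupling of the α-oxygenated secondary alkylzinc** with an ortho-substituted, electron-rich aryl bromide would leave the configuration to the retention of three successive organometallic events, against β-hydride elimination.
- **The ortho-lithiation/carboxylation** would expose the benzylic ether to alkyllithium near room temperature and then release a para-hydroxybenzylic ether in acid. Several further steps (two acetal protections, a carbamoylation) would add no skeletal bond.

**Plan of the new route**

The retrosynthesis cuts two bonds of ring A at once: the aryl–oxygen bond C6–O of the diaryl ether and the C1–CO2H bond. The ether oxygen stays on ring B throughout.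
Both bonds form in one operation when a ring A aryne (C1≡C6) takes up a ring B phenoxide and CO2.
The feature that allows this: ring A carries CO2H (C1) and OAr (C6) on neighbouring carbons, and C1 is flanked by the C2 methoxy group. This is the pattern a 3-methoxybenzyne delivers, with the nucleophile at the aryne carbon remote from OMe and the electrophile beside OMe.
Ring A is finished first as a 2-(trimethylsilyl)aryl triflate carrying the (R)-ether (set by catalytic asymmetric isobutylation of an aldehyde). Ring B is finished second as a protected catechol aldehyde. Neither ring is built, and the diaryl ether core arises only in the key step, at ring A and not at ring B.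
No secondary alkylmetal coupling and no substitution on a fluoroarene occur. No phenoxide para to the benzylic ether occurs either: the ring A oxygen used to direct silylation is meta to the side chain and leaves as triflate.

Key step: step 10

Remark on the chemistry: the (R)-BINOLate titanium catalyst of step 2 is taken to deliver the alkyl group to the Re face of aryl aldehydes, as in related alkylations of benzaldehyde; if the sense proved opposite, (S)-BINOL would be used and nothing else would change.

**Route**

Step 1
Reactants: 1 3-hydroxy-2-methoxybenzaldehyde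
Product: 2 3-formyl-2-methoxyphenyl N,N-diethylcarbamate
Conditions: Et2NCOCl, K2CO3, MeCN, reflux
Reagents that add atoms: N,N-diethylcarbamoyl chloride, CCN(CC)C(=O)Cl
Why: O-carbamoylation (nucleophilic acyl substitution) of the phenoxide installs the group that later directs ortho-lithiation, and the aldehyde is inert to carbonate base.

Step 2
Reactants: 2 3-formyl-2-methoxyphenyl N,N-diethylcarbamate
Product: 3 3-[(1R)-1-hydroxy-3-methylbutyl]-2-methoxyphenyl N,N-diethylcarbamate
Conditions: i-BuMgBr premixed with bis[2-(dimethylamino)ethyl] ether, Ti(OiPr)4, (R)-1,1'-bi-2-naphthol (15 mol %), MTBE, 0 °C; aq. HCl work-up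
Reagents that add atoms: isobutylmagnesium bromide, CC(C)C[Mg]Br
Why: Titanium BINOLate-catalysed enantioselective 1,2-addition of a Grignard-derived isobutyltitanium reagent to an aromatic aldehyde, in which the amine ether additive suppresses the uncatalysed background addition and the (R)-BINOLate complex should pass the isobutyl group to the Re face of the formyl group to give the (R)-carbinol, the hindered diethylcarbamate being left alone at 0 °C.

Step 3
Reactants: 3 3-[(1R)-1-hydroxy-3-methylbutyl]-2-methoxyphenyl N,N-diethylcarbamate
Product: 5 2-methoxy-3-[(1R)-1-methoxy-3-methylbutyl]phenyl N,N-diethylcarbamate, via sodium alkoxide 4 (not isolated)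
Conditions: NaH, MeI, THF, 0 °C → rt
Reagents that add atoms: iodomethane, CI
Why: Williamson ether synthesis alkylates at oxygen only, so the configuration is kept, and the tertiary carbamate has no N–H and resists the alkoxide.

Step 4
Reactants: 5 2-methoxy-3-[(1R)-1-methoxy-3-methylbutyl]phenyl N,N-diethylcarbamate
Product: 7 2-methoxy-3-[(1R)-1-methoxy-3-methylbutyl]-6-(trimethylsilyl)phenyl N,N-diethylcarbamate, via aryllithium 6 (not isolated)
Conditions: s-BuLi, TMEDA, THF, –78 °C; Me3SiCl, –78 °C → rt
Reagents that add atoms: chlorotrimethylsilane, C[Si](C)(C)Cl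
Why: Directed ortho-metalation, in which the carbamate is the strongest director on the ring and has a single free ortho position (C6 of ring A), so that lithiation at –78 °C should be faster than deprotonation of the benzylic C–H or the anionic ortho-Fries shift, and the silyl chloride quench gives the arylsilane.

Step 5
Reactants: 7 2-methoxy-3-[(1R)-1-methoxy-3-methylbutyl]-6-(trimethylsilyl)phenyl N,N-diethylcarbamate
Product: 8 2-methoxy-3-[(1R)-1-methoxy-3-methylbutyl]-6-(trimethylsilyl)phenol
Conditions: LiAlH4, THF, 0 °C → reflux; aq. potassium sodium tartrate work-up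
Reagents that add atoms: none
Why: Hydride reduction of the carbamate carbonyl (acyl–oxygen cleavage) frees a phenoxide that is meta to the side chain, so no quinone methide can form, and the aryl–silicon bond and the benzylic ether are inert to hydride.

Step 6
Reactants: 8 2-methoxy-3-[(1R)-1-methoxy-3-methylbutyl]-6-(trimethylsilyl)phenol
Product: 9 2-methoxy-3-[(1R)-1-methoxy-3-methylbutyl]-6-(trimethylsilyl)phenyl trifluoromethanesulfonate
Conditions: Tf2O, pyridine, CH2Cl2, 0 °C
Reagents that add atoms: trifluoromethanesulfonic anhydride, O=S(=O)(OS(=O)(=O)C(F)(F)F)C(F)(F)F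
Why: O-Sulfonylation of the hindered phenol gives the 2-(trimethylsilyl)aryl triflate, the standard fluoride-triggered aryne precursor, under conditions that do not touch the stereocentre.

Step 7
Reactants: 10 2-hydroxy-3-methoxy-5-methylbenzaldehyde
Product: 11 2,3-dihydroxy-5-methylbenzaldehyde
Conditions: BBr3, CH2Cl2, –78 → 0 °C; H2O
Reagents that add atoms: none
Why: Lewis-acid cleavage of the aryl methyl ether (bromide attacks the methyl group of the boron-complexed ether), a standard conversion of ortho-vanillin-type aldehydes into catechol aldehydes, is placed on a fragment that has no acid-sensitive group.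

Step 8
Reactants: 11 2,3-dihydroxy-5-methylbenzaldehyde
Product: 13 3-(allyloxy)-2-hydroxy-5-methylbenzaldehyde, via disodium catecholate 12 (not isolated)
Conditions: NaH (2.2 equiv), DMSO, rt; allyl bromide (1.0 equiv), rt; dilute HCl work-up
Reagents that add atoms: allyl bromide, C=CCBr
Why: Regioselective Williamson alkylation of the catechol dianion, in which the 2-oxide is delocalised into the ortho-formyl group and held in a sodium chelate, so one equivalent of allyl bromide should react at the more nucleophilic 3-oxide.

Step 9
Reactants: 13 3-(allyloxy)-2-hydroxy-5-methylbenzaldehyde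
Product: 14 2-(allyloxy)-6-(1,3-dioxolan-2-yl)-4-methylphenol
Conditions: HOCH2CH2OH, TsOH·H2O (cat.), benzene, reflux (Dean–Stark)
Reagents that add atoms: ethane-1,2-diol, OCCO
Why: Acid-catalysed acetalisation with azeotropic removal of water masks the aldehyde, which would otherwise trap the aryl anion of the key step as a xanthenol, while the allyl ether is stable to acid and the temperature stays far below that of a Claisen rearrangement.

Step 10
Reactants: 9 2-methoxy-3-[(1R)-1-methoxy-3-methylbutyl]-6-(trimethylsilyl)phenyl trifluoromethanesulfonate; 14 2-(allyloxy)-6-(1,3-dioxolan-2-yl)-4-methylphenol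
Product: 19 6-[2-(allyloxy)-6-(1,3-dioxolan-2-yl)-4-methylphenoxy]-2-methoxy-3-[(1R)-1-methoxy-3-methylbutyl]benzoic acid, via potassium phenoxide 15 (not isolated), via aryne 16 (not isolated), via arylpotassium 17 (not isolated), via potassium carboxylate 18 (not isolated)
Conditions: 14 (1.5 equiv), KH, THF, 0 °C; 18-crown-6, CO2 (1 atm), then 9 and KF, 0 °C → rt; cold dilute HCl to pH 4
Reagents that add atoms: carbon dioxide, O=C=O
Why: Proposed new method: fluoride removes the silyl group of 9 and triflate leaves to give the 3-methoxy-4-alkylbenzyne 16, the potassium phenoxide 15 adds through oxygen to the aryne carbon remote from the methoxy group (C6 of ring A), and the resulting aryl anion 17, which sits at C1 beside the inductively stabilising methoxy group, is carboxylated by CO2 before it can find a proton. The closest known reaction types are the fluoride-induced three-component coupling of arynes, amines and CO2 to anthranilic acids and the O-arylation of phenols by arynes; here an anionic oxygen nucleophile takes the place of the amine, which is why the step carries the label. No ring is closed: the diaryl ether core arises by intermolecular C6–O bond formation and the carboxyl carbon is attached to C1 in the same operation. No stereocentre is formed, and the (R)-benzylic ether meets neither acid nor strong base nor a para-phenoxide. The step needs regioselectivity (oxygen at C6, carbon at C1), which the methoxy group beside the triple bond should secure by distorting the aryne and by shielding C1 from the hindered phenoxide. It also needs carboxylation to outrun protonation and C-arylation, which the proton-free medium (KH-derived phenoxide in THF), the masked aldehyde and the blocked ortho and para positions of 15 should secure.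

Step 11
Reactants: 19 6-[2-(allyloxy)-6-(1,3-dioxolan-2-yl)-4-methylphenoxy]-2-methoxy-3-[(1R)-1-methoxy-3-methylbutyl]benzoic acid
Product: 21 6-(2-formyl-6-hydroxy-4-methylphenoxy)-2-methoxy-3-[(1R)-1-methoxy-3-methylbutyl]benzoic acid, via phenol acetal 20 (not isolated)
Conditions: Pd(PPh3)4 (5 mol %), morpholine, THF, rt; then 0.5 M HCl (aq), THF, rt
Reagents that add atoms: water, O
Why: Tsuji–Trost-type deallylation (zerovalent palladium ionises the aryl allyl ether to a π-allyl complex that morpholine captures) frees the phenol under neutral conditions, and brief dilute acid then hydrolyses the dioxolane, conditions under which the benzylic methyl ether (carboxyl meta to it) should not ionise, so (R) is kept.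

**Compound list**

1 | 3-hydroxy-2-methoxybenzaldehyde | COc1c(O)cccc1C=O | starting material
2 | 3-formyl-2-methoxyphenyl N,N-diethylcarbamate | CCN(CC)C(=O)Oc1cccc(C=O)c1OC | intermediate
3 | 3-[(1R)-1-hydroxy-3-methylbutyl]-2-methoxyphenyl N,N-diethylcarbamate | CCN(CC)C(=O)Oc1cccc([C@@H](CC(C)C)O)c1OC | intermediate
4 | sodium alkoxide of 3 | CCN(CC)C(=O)Oc1cccc([C@@H](CC(C)C)[O-])c1OC.[Na+] | intermediate
5 | 2-methoxy-3-[(1R)-1-methoxy-3-methylbutyl]phenyl N,N-diethylcarbamate | CCN(CC)C(=O)Oc1cccc([C@@H](CC(C)C)OC)c1OC | intermediate
6 | aryllithium of 5, lithium ortho to the carbamate (C6 of ring A) | CCN(CC)C(=O)Oc1c([Li])ccc([C@@H](CC(C)C)OC)c1OC | intermediate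
7 | 2-methoxy-3-[(1R)-1-methoxy-3-methylbutyl]-6-(trimethylsilyl)phenyl N,N-diethylcarbamate | CCN(CC)C(=O)Oc1c([Si](C)(C)C)ccc([C@@H](CC(C)C)OC)c1OC | intermediate
8 | 2-methoxy-3-[(1R)-1-methoxy-3-methylbutyl]-6-(trimethylsilyl)phenol | COc1c(O)c([Si](C)(C)C)ccc1[C@@H](CC(C)C)OC | intermediate
9 | 2-methoxy-3-[(1R)-1-methoxy-3-methylbutyl]-6-(trimethylsilyl)phenyl trifluoromethanesulfonate | COc1c(OS(=O)(=O)C(F)(F)F)c([Si](C)(C)C)ccc1[C@@H](CC(C)C)OC | intermediate
10 | 2-hydroxy-3-methoxy-5-methylbenzaldehyde | COc1cc(C)cc(C=O)c1O | starting material
11 | 2,3-dihydroxy-5-methylbenzaldehyde | Cc1cc(O)c(O)c(C=O)c1 | intermediate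
12 | disodium 3-formyl-5-methylbenzene-1,2-diolate | Cc1cc([O-])c([O-])c(C=O)c1.[Na+].[Na+] | intermediate
13 | 3-(allyloxy)-2-hydroxy-5-methylbenzaldehyde | C=CCOc1cc(C)cc(C=O)c1O | intermediate
14 | 2-(allyloxy)-6-(1,3-dioxolan-2-yl)-4-methylphenol | C=CCOc1cc(C)cc(C2OCCO2)c1O | intermediate
15 | potassium phenoxide of 14 | C=CCOc1cc(C)cc(C2OCCO2)c1[O-].[K+] | intermediate
16 | 3-methoxy-4-[(1R)-1-methoxy-3-methylbutyl]benzyne (triple bond C1≡C6 of ring A) | COC1=C([C@@H](CC(C)C)OC)C=CC#C1 | intermediate
17 | arylpotassium from 15 and 16, metal at C1 of ring A between OMe and OAr | COc1c([K])c(Oc2c(OCC=C)cc(C)cc2C2OCCO2)ccc1[C@@H](CC(C)C)OC | intermediate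
18 | potassium 6-[2-(allyloxy)-6-(1,3-dioxolan-2-yl)-4-methylphenoxy]-2-methoxy-3-[(1R)-1-methoxy-3-methylbutyl]benzoate | COc1c(C(=O)[O-])c(Oc2c(OCC=C)cc(C)cc2C2OCCO2)ccc1[C@@H](CC(C)C)OC.[K+] | intermediate
19 | 6-[2-(allyloxy)-6-(1,3-dioxolan-2-yl)-4-methylphenoxy]-2-methoxy-3-[(1R)-1-methoxy-3-methylbutyl]benzoic acid | COc1c(C(=O)O)c(Oc2c(OCC=C)cc(C)cc2C2OCCO2)ccc1[C@@H](CC(C)C)OC | intermediate
20 | 6-[2-(1,3-dioxolan-2-yl)-6-hydroxy-4-methylphenoxy]-2-methoxy-3-[(1R)-1-methoxy-3-methylbutyl]benzoic acid | COc1c(C(=O)O)c(Oc2c(O)cc(C)cc2C2OCCO2)ccc1[C@@H](CC(C)C)OC | intermediate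
21 | 6-(2-formyl-6-hydroxy-4-methylphenoxy)-2-methoxy-3-[(1R)-1-methoxy-3-methylbutyl]benzoic acid (CNP0328949.1) | COc1c([C@@H](CC(C)C)OC)ccc(Oc2c(O)cc(C)cc2C=O)c1C(=O)O | target

**Step count and risks**

Total steps: 11 (ring A fragment, steps 1–6; ring B fragment, steps 7–9; union and end, steps 10–11).
Longest linear sequence: 8 steps (steps 1–6, 10, 11).

Steps most likely to fail:

1. **Step 10 (Proposed new method).** The aryl anion may be protonated before it is carboxylated, by adventitious or intramolecular C–H acids. The phenoxide may also add through its CO2 adduct (the aryl carbonate) and then suffer acyl migration, so that the carboxyl group does not arrive at C1. The fallback uses known chemistry, sets out from 9 and comes back at 19. Compound 9 would be treated with CsF and I2 in MeCN, so that the aryne inserts into the iodine–iodine bond and gives 1,2-diiodo-3-methoxy-4-[(1R)-1-methoxy-3-methylbutyl]benzene F1. Iodine–magnesium exchange with i-PrMgCl·LiCl at –78 °C is expected at the iodine flanked by the methoxy group (chelation, relief of strain). Carboxylation with CO2 would then give 6-iodo-2-methoxy-3-[(1R)-1-methoxy-3-methylbutyl]benzoic acid F2. An Ullmann ether synthesis of F2 with phenol 14 (CuI, picolinic acid, K3PO4, DMSO, 80–90 °C), helped by the ortho-carboxylate, would return to 19.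

2. **Step 4.** Deprotonation at the benzylic C–H beside oxygen (erosion of configuration, Wittig-type rearrangement) or anionic ortho-Fries migration of the carbamoyl group may compete with ortho-lithiation. The fallback silylates before the stereocentre exists, sets out from 2 and comes back at 7. Compound 2 would be masked in the flask as its lithium α-amino alkoxide by addition of lithium 4-methylpiperazin-1-ide at –78 °C, lithiated ortho to the carbamate with s-BuLi/TMEDA and quenched with Me3SiCl. Aqueous work-up would restore the aldehyde and give 3-formyl-2-methoxy-6-(trimethylsilyl)phenyl N,N-diethylcarbamate F3. The isobutylation of step 2 would give 3-[(1R)-1-hydroxy-3-methylbutyl]-2-methoxy-6-(trimethylsilyl)phenyl N,N-diethylcarbamate F4, and the methylation of step 3 would return to 7.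

3. **Step 2.** Facial selectivity may be poor, because the ortho-methoxy and carbamate oxygens can chelate titanium, and β-hydride transfer from the isobutyl reagent may reduce the aldehyde. The fallback sets the centre by reduction instead of addition, sets out from 2 and comes back at 3. Uncatalysed addition of i-BuMgBr (THF, –78 °C) would give racemic 3-(1-hydroxy-3-methylbutyl)-2-methoxyphenyl N,N-diethylcarbamate F5. MnO2 in CH2Cl2 would oxidise the benzylic alcohol to 2-methoxy-3-(3-methylbutanoyl)phenyl N,N-diethylcarbamate F6. Corey–Bakshi–Shibata reduction with (S)-1-methyl-3,3-diphenyltetrahydro-1H,3H-pyrrolo[1,2-c][1,3,2]oxazaborole and BH3·SMe2 should then give the (R)-alcohol 3, with the aryl group as the large substituent, as in the reduction of acetophenone to (R)-1-phenylethanol.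

**Further compounds**

F1 | step 10 | 1,2-diiodo-3-methoxy-4-[(1R)-1-methoxy-3-methylbutyl]benzene | COc1c(I)c(I)ccc1[C@@H](CC(C)C)OC
F2 | step 10 | 6-iodo-2-methoxy-3-[(1R)-1-methoxy-3-methylbutyl]benzoic acid | COc1c(C(=O)O)c(I)ccc1[C@@H](CC(C)C)OC
F3 | step 4 | 3-formyl-2-methoxy-6-(trimethylsilyl)phenyl N,N-diethylcarbamate | CCN(CC)C(=O)Oc1c([Si](C)(C)C)ccc(C=O)c1OC
F4 | step 4 | 3-[(1R)-1-hydroxy-3-methylbutyl]-2-methoxy-6-(trimethylsilyl)phenyl N,N-diethylcarbamate | CCN(CC)C(=O)Oc1c([Si](C)(C)C)ccc([C@@H](CC(C)C)O)c1OC
F5 | step 2 | racemic 3-(1-hydroxy-3-methylbutyl)-2-methoxyphenyl N,N-diethylcarbamate | CCN(CC)C(=O)Oc1cccc(C(CC(C)C)O)c1OC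
F6 | step 2 | 2-methoxy-3-(3-methylbutanoyl)phenyl N,N-diethylcarbamate | CCN(CC)C(=O)Oc1cccc(C(=O)CC(C)C)c1OC
A1 | direct plan | 6-hydroxy-2-methoxy-3-[(1R)-1-methoxy-3-methylbutyl]benzoic acid | COc1c(C(=O)O)c(O)ccc1[C@@H](CC(C)C)OC
A2 | direct plan | 2-fluoro-5-methyl-3-(tetrahydropyran-2-yloxy)benzaldehyde | Cc1cc(C=O)c(F)c(OC2CCCCO2)c1
A3 | direct plan | (S)-chloro[1-(diisopropylcarbamoyloxy)-3-methylbutyl]zinc | Cl[Zn][C@@H](CC(C)C)OC(=O)N(C(C)C)C(C)C
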